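**Retrosynthetic overview**

- Target ⇒ achiral 2-acyl-3-hydroxyfuran carrying a (Z)-dimethoxy-enone α-keto methyl ester, by an intramolecular aldol that closes the cyclopentenone and sets both stereocentres (net benzilic ester ring contraction).
- That keto ester ⇒ racemic spiro[4.5]ene-tetraone, by retro-Claisen methanolysis of the 1,2-dione carbonyl next to the spiro carbon.
- Spiro-tetraone ⇒ 3-aroylacetyl-2-hydroxy-5,6-dimethoxy-1,4-benzoquinone (the ring-opened 5,8-quinone of an isothymusin-type flavone), by oxidative C–O spirocyclisation that forms the 3(2H)-furanone.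
- Hydroxyquinone ⇒ aldol adduct of 2'-hydroxy-4',5',6'-trimethoxyacetophenone and 4-silyloxybenzaldehyde, by alcohol oxidation, phenol ortho-oxygenation and hydrolysis.
- Ring order: A ring bought → spiro-furanone (oxidative) → six-to-five contraction of the carbocycle, as in the proposed biogenesis.

Assumption: 1 and 2 are taken as catalogue compounds (1 is otherwise one Friedel–Crafts step from 3,4,5-trimethoxyphenol).
Assumption: the sense of induction of the step 4 catalyst cannot be predicted with certainty; the quinine-derived squaramide is written, and its quinidine-derived pseudo-enantiomer is used instead if it proves to give the antipode.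

**Step 1**
Reactants: 1 1-(6-hydroxy-2,3,4-trimethoxyphenyl)ethan-1-one; 2 4-[(tert-butyldimethylsilyl)oxy]benzaldehyde
Product: 3 rac-3-{4-[(tert-butyldimethylsilyl)oxy]phenyl}-3-hydroxy-1-(6-hydroxy-2,3,4-trimethoxyphenyl)propan-1-one
Conditions: LDA (2.2 equiv), THF, −78 °C; then 2, −78 °C; AcOH quench at −78 °C
Reagents that add atoms: none
Why: Directed aldol addition of the phenoxide/kinetic enolate dianion of 1 to the non-enolisable aldehyde 2, with a cold acidic quench to prevent retro-aldol or dehydration; the carbinol centre is racemic and is removed by oxidation in step 2.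

**Step 2**
Reactants: 3 rac-3-{4-[(tert-butyldimethylsilyl)oxy]phenyl}-3-hydroxy-1-(6-hydroxy-2,3,4-trimethoxyphenyl)propan-1-one
Product: 5 2-hydroxy-3-{3-[4-(tert-butyldimethylsilyloxy)phenyl]-3-oxopropanoyl}-5,6-dimethoxycyclohexa-2,5-diene-1,4-dione, via o-quinone diketone 4 (not isolated)
Conditions: IBX (2.6 equiv), DMSO, 23 °C; then sat. aq NaHCO3–THF, 0 °C, Ar; then 1 M HCl to pH 3, 0 °C
Reagents that add atoms: IBX, O=C1OI(=O)(O)c2ccccc12; water, O
Why: IBX oxidises the benzylic β-hydroxy ketone to the β-diketone (the faster event) and then transfers oxygen to the only free ortho position of the phenol (IBX ortho-oxygenation to the o-quinone), after which the methoxy group vinylogous to both the ring carbonyl and the side-chain carbonyl is displaced by water (addition–elimination) to give the 2-hydroxy-1,4-benzoquinone as its stabilised sodium salt; the cold bicarbonate and brief pH 3 work-up should leave the aryl silyl ether intact, and no stereocentre remains.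

**Step 3**
Reactants: 5 2-hydroxy-3-{3-[4-(tert-butyldimethylsilyloxy)phenyl]-3-oxopropanoyl}-5,6-dimethoxycyclohexa-2,5-diene-1,4-dione
Product: 6 rac-2-{4-[(tert-butyldimethylsilyl)oxy]phenyl}-8,9-dimethoxy-1-oxaspiro[4.5]deca-2,8-diene-4,6,7,10-tetraone
Conditions: PhI(OAc)2 (1.05 equiv), CH2Cl2–HFIP 4:1, −20 to 0 °C; filtration through dry silica, used at once
Reagents that add atoms: none
Why: Kita-type iodine(III) oxidative spirocyclisation (intramolecular α-oxygenation of an enolised β-tricarbonyl), in which the acidic hydroxyquinone OH exchanges onto iodine and the side-chain enol oxygen attacks C-3 in a 5-exo mode with loss of PhI and acetate to form the 3(2H)-furanone; the spiro centre is formed racemic, which does not matter because step 4 erases and resets it.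

**Step 4**
Reactants: 6 rac-2-{4-[(tert-butyldimethylsilyl)oxy]phenyl}-8,9-dimethoxy-1-oxaspiro[4.5]deca-2,8-diene-4,6,7,10-tetraone
Product: 9 methyl (5S,6R)-6-hydroxy-2-(4-hydroxyphenyl)-7,8-dimethoxy-4,9-dioxo-1-oxaspiro[4.4]nona-2,7-diene-6-carboxylate, via furanol keto ester 7 (not isolated), via silyl ether 8 (not isolated)
Conditions: 9-amino(9-deoxy)epi-quinine 3,5-bis(trifluoromethyl)phenyl squaramide (10 mol%), MeOH (5 equiv), CH2Cl2, −40 °C; then HF·pyridine, THF, 0 °C
Reagents that add atoms: methanol, CO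
Why: Proposed new method: a catalytic enantioconvergent benzilic ester ring contraction, in which the amine–squaramide delivers MeOH to the most electrophilic ketone C-6 of 6 (as in cinchona-catalysed anhydride methanolysis), the hemiketal fragments by retro-Claisen with the C-5 carbanion leaving as an aromatic 2-acylfuran-3-olate (isomaltol-type, pKa about 6) so that the racemic spiro centre is erased in achiral 7, and the quinuclidinium/squaramide ion pair then directs the 5-exo aldol of the furanolate ipso carbon onto the hydrogen-bonded α-keto ester through an open transition state (furanolate oxygen anti to ketone oxygen), setting C-5 (S) and C-6 (R) together with 6-OH cis to O-1; the closest known reactions are the benzilic ester rearrangement and bifunctional squaramide-catalysed additions of acidic enols to α-keto esters, and HF·pyridine finally cleaves the aryl silyl ether under acidic conditions that suppress retro-aldol.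

**Compound list**

1 | 1-(6-hydroxy-2,3,4-trimethoxyphenyl)ethan-1-one | CC(=O)c1c(O)cc(OC)c(OC)c1OC | starting material
2 | 4-[(tert-butyldimethylsilyl)oxy]benzaldehyde | O=Cc1ccc(O[Si](C)(C)C(C)(C)C)cc1 | starting material
3 | rac-3-{4-[(tert-butyldimethylsilyl)oxy]phenyl}-3-hydroxy-1-(6-hydroxy-2,3,4-trimethoxyphenyl)propan-1-one | COc1cc(O)c(C(=O)CC(O)c2ccc(O[Si](C)(C)C(C)(C)C)cc2)c(OC)c1OC | intermediate
4 | 3-{3-[4-(tert-butyldimethylsilyloxy)phenyl]-3-oxopropanoyl}-4,5,6-trimethoxycyclohexa-3,5-diene-1,2-dione | COC1=C(OC)C(=O)C(=O)C(C(=O)CC(=O)c2ccc(O[Si](C)(C)C(C)(C)C)cc2)=C1OC | intermediate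
5 | 2-hydroxy-3-{3-[4-(tert-butyldimethylsilyloxy)phenyl]-3-oxopropanoyl}-5,6-dimethoxycyclohexa-2,5-diene-1,4-dione | COC1=C(OC)C(=O)C(C(=O)CC(=O)c2ccc(O[Si](C)(C)C(C)(C)C)cc2)=C(O)C1=O | intermediate
6 | rac-2-{4-[(tert-butyldimethylsilyl)oxy]phenyl}-8,9-dimethoxy-1-oxaspiro[4.5]deca-2,8-diene-4,6,7,10-tetraone | COC1=C(OC)C(=O)C2(OC(c3ccc(O[Si](C)(C)C(C)(C)C)cc3)=CC2=O)C(=O)C1=O | intermediate
7 | methyl (3Z)-5-[5-{4-[(tert-butyldimethylsilyl)oxy]phenyl}-3-hydroxyfuran-2-yl]-3,4-dimethoxy-2,5-dioxopent-3-enoate | COC(=O)C(=O)/C(OC)=C(OC)\C(=O)c1oc(-c2ccc(O[Si](C)(C)C(C)(C)C)cc2)cc1O | intermediate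
8 | methyl (5S,6R)-2-{4-[(tert-butyldimethylsilyl)oxy]phenyl}-6-hydroxy-7,8-dimethoxy-4,9-dioxo-1-oxaspiro[4.4]nona-2,7-diene-6-carboxylate | COC(=O)[C@@]1(O)C(OC)=C(OC)C(=O)[C@]12OC(c1ccc(O[Si](C)(C)C(C)(C)C)cc1)=CC2=O | intermediate
9 | methyl (5S,6R)-6-hydroxy-2-(4-hydroxyphenyl)-7,8-dimethoxy-4,9-dioxo-1-oxaspiro[4.4]nona-2,7-diene-6-carboxylate | COC(=O)[C@@]1(O)C(OC)=C(OC)C(=O)[C@]12OC(c1ccc(O)cc1)=CC2=O | target

**Totals**

Total step count: 4. Longest linear sequence: 4 steps (1 → 3 → 5 → 6 → 9).

**Steps most likely to fail**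

Step 4 is the most exposed. A competing concerted 1,2-shift would transmit the racemic spiro centre into the product, the aldol may give the wrong diastereomer, and the product can erode by retro-aldol if left on the basic catalyst. The fallback separates ring opening from ring closure and uses chelation by a chiral Lewis acid instead of ion pairing. It sets out from 6: silylative retro-Claisen opening with MeOSiMe3 and catalytic TMSOTf (CH2Cl2, −78 °C) gives methyl (3Z)-5-[5-{4-[(tert-butyldimethylsilyl)oxy]phenyl}-3-[(trimethylsilyl)oxy]furan-2-yl]-3,4-dimethoxy-2,5-dioxopent-3-enoate F6. An intramolecular Mukaiyama aldol catalysed by [Cu(t-Bu-box)](OTf)2 (two-point binding of the α-keto ester, open transition state, ligand enantiomer chosen by experiment) then gives methyl (5S,6R)-2-{4-[(tert-butyldimethylsilyl)oxy]phenyl}-7,8-dimethoxy-4,9-dioxo-6-[(trimethylsilyl)oxy]-1-oxaspiro[4.4]nona-2,7-diene-6-carboxylate F7. HF·pyridine removes both silyl groups, and the fallback comes back to the route at 9.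

Step 3 may fail because the side-chain diketone carbon can compete with the ring carbon for iodine(III), and the hydroxyquinone is an untested substrate for this spirocyclisation. The fallback switches from electrophilic oxidation of the enol to nucleophilic epoxidation of a quinone in which the side-chain carbon is masked. It sets out from 5: acid-catalysed cyclodehydration (TsOH cat., benzene, 4 Å MS) gives 2-{4-[(tert-butyldimethylsilyl)oxy]phenyl}-6,7-dimethoxy-4H-chromene-4,5,8-trione F4. Weitz–Scheffer epoxidation (t-BuOOH, cat. DBU, CH2Cl2, 0 °C) of the doubly activated ring-fusion double bond gives rac-4a,8a-epoxy-2-{4-[(tert-butyldimethylsilyl)oxy]phenyl}-6,7-dimethoxy-4a,8a-dihydro-4H-chromene-4,5,8-trione F5. On silica or with catalytic Sc(OTf)3 the epoxide ionises at C-8a, the C-4a alkoxide closes onto C-2 and the old pyranone oxygen becomes the C-8a ketone, so the fallback comes back to the route at 6.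

Step 2 may fail because the ortho-acyl group deactivates the phenol toward oxygen transfer from IBX, and the diketone can be over-oxidised. The fallback installs the oxygen by formylation and Dakin oxidation before the side chain is built. It sets out from 1: Rieche formylation (Cl2CHOMe, TiCl4, CH2Cl2) at the only free ring position gives 3-acetyl-2-hydroxy-4,5,6-trimethoxybenzaldehyde F1. Dakin oxidation (H2O2, NaOH, 0 °C, Ar) gives 1-(2,3-dihydroxy-4,5,6-trimethoxyphenyl)ethan-1-one F2. Trianion aldol (LDA, 3.3 equiv, THF, −78 °C) with 2 gives rac-3-{4-[(tert-butyldimethylsilyl)oxy]phenyl}-1-(2,3-dihydroxy-4,5,6-trimethoxyphenyl)-3-hydroxypropan-1-one F3. IBX then only has to dehydrogenate (alcohol to ketone, catechol to o-quinone), so the fallback comes back to the route at 4, which is hydrolysed to 5 as in step 2.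

**Further compounds**

F1 | step 2 | 3-acetyl-2-hydroxy-4,5,6-trimethoxybenzaldehyde | CC(=O)c1c(O)c(C=O)c(OC)c(OC)c1OC
F2 | step 2 | 1-(2,3-dihydroxy-4,5,6-trimethoxyphenyl)ethan-1-one | CC(=O)c1c(O)c(O)c(OC)c(OC)c1OC
F3 | step 2 | rac-3-{4-[(tert-butyldimethylsilyl)oxy]phenyl}-1-(2,3-dihydroxy-4,5,6-trimethoxyphenyl)-3-hydroxypropan-1-one | COc1c(O)c(O)c(C(=O)CC(O)c2ccc(O[Si](C)(C)C(C)(C)C)cc2)c(OC)c1OC
F4 | step 3 | 2-{4-[(tert-butyldimethylsilyl)oxy]phenyl}-6,7-dimethoxy-4H-chromene-4,5,8-trione | COC1=C(OC)C(=O)C2=C(C1=O)C(=O)C=C(c1ccc(O[Si](C)(C)C(C)(C)C)cc1)O2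
F5 | step 3 | rac-4a,8a-epoxy-2-{4-[(tert-butyldimethylsilyl)oxy]phenyl}-6,7-dimethoxy-4a,8a-dihydro-4H-chromene-4,5,8-trione | COC1=C(OC)C(=O)C23OC2(C1=O)C(=O)C=C(c1ccc(O[Si](C)(C)C(C)(C)C)cc1)O3
F6 | step 4 | methyl (3Z)-5-[5-{4-[(tert-butyldimethylsilyl)oxy]phenyl}-3-[(trimethylsilyl)oxy]furan-2-yl]-3,4-dimethoxy-2,5-dioxopent-3-enoate | COC(=O)C(=O)/C(OC)=C(OC)\C(=O)c1oc(-c2ccc(O[Si](C)(C)C(C)(C)C)cc2)cc1O[Si](C)(C)C
F7 | step 4 | methyl (5S,6R)-2-{4-[(tert-butyldimethylsilyl)oxy]phenyl}-7,8-dimethoxy-4,9-dioxo-6-[(trimethylsilyl)oxy]-1-oxaspiro[4.4]nona-2,7-diene-6-carboxylate | COC(=O)[C@@]1(O[Si](C)(C)C)C(OC)=C(OC)C(=O)[C@]12OC(c1ccc(O[Si](C)(C)C(C)(C)C)cc1)=CC2=O
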